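**Plan**

1. Retrosynthesis: (a) open the hemiketal O–C bond of the dihydrofuran ring (ring–chain tautomer: free 7-OH of the flavonol plus a 4-hydroxybenzoyl ketone); (b) cut the benzofuranone O-1–C-2 bond at the spiro carbon; (c) cut the C-2–aroyl bond (acyl shift from oxygen); (d) cut the aryl–CH2 bond between C-8 of the flavonol and the ketone α-carbon. This leads back to kaempferol, a phloroacetophenone dibenzyl ether and 4-(benzyloxy)benzoyl chloride.
2. Enabling feature: the spiro carbon lies between two carbonyl-level carbons (C-3 of the benzofuranone and the hemiketal carbon, a masked aroyl group). With the ether bond cut it is the central C–H of a 2-aryl-1,3-diketone, and the ring A phenol oxygen sits ortho to one of those carbonyls. An oxidative enol–phenol C–O coupling therefore closes the five-membered ring and creates the quaternary centre in one event.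
3. Forward order: kaempferol is benzylated and iodinated at C-8; ketone α-arylation joins the two phloroglucinol-derived halves; aroylation with acyl shift gives the diketone; the key oxidation closes the benzofuranone ring; hydrogenolysis frees the 7-OH, which closes the dihydrofuran hemiketal ring last.
4. Stereochemistry: the quaternary carbon is set in the key step by a chiral quaternary ammonium hypoiodite catalyst; the hemiketal carbon follows from it under thermodynamic control.
5. Helper groups: the benzyl ether on the flavonol 7-oxygen keeps the diketone open (no benzofuran, no quinone methide) until the last step; a MOM group masks the ring A phenol during the arylation only.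

Key step: step 7

Remark (assumption): the hemiketal carbon is taken to equilibrate by ring–chain tautomerism to the drawn diastereomer (hydroxyl syn to the C-3 carbonyl, aryl syn to the ring oxygen O-1); the antipode of the ammonium catalyst is the one that leads to the (2R)-ketone 12, which has the same spatial arrangement as the (2S) spiro carbon of the target.

**Route**

Step 1
Reactants: 1 kaempferol
Product: 2 3,5,7-tris(benzyloxy)-2-[4-(benzyloxy)phenyl]-4H-chromen-4-one
Conditions: BnBr (6 equiv), Cs2CO3, DMF, 60 °C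
Reagents that add atoms: benzyl bromide, BrCc1ccccc1
Why: Williamson etherification of all four hydroxyl groups, the chelated 5-OH needing Cs2CO3 and heat; no stereocentre is formed.

Step 2
Reactants: 2 tetra-O-benzylkaempferol
Product: 3 3,5,7-tris(benzyloxy)-2-[4-(benzyloxy)phenyl]-8-iodo-4H-chromen-4-one
Conditions: NIS, TFA (cat.), MeCN–CH2Cl2, 0 °C to rt
Reagents that add atoms: N-iodosuccinimide, O=C1CCC(=O)N1I
Why: Electrophilic aromatic iodination should go to C-8 of ring A, which is activated by the 5- and 7-benzyloxy groups and the ring oxygen and is less crowded than C-6 between two benzyloxy groups, the usual site for 5,7-dialkoxyflavones; no stereocentre is formed.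

Step 3
Reactants: 4 1-[2,4-bis(benzyloxy)-6-hydroxyphenyl]ethan-1-one
Product: 5 1-[2,4-bis(benzyloxy)-6-(methoxymethoxy)phenyl]ethan-1-one
Conditions: NaH, MOMCl, DMF, 0 °C to rt
Reagents that add atoms: chloromethyl methyl ether, COCCl
Why: O-Alkylation of the sodium phenoxide (Williamson-type acetal formation) masks the phenol that would otherwise interfere with the enolate coupling; no stereocentre is formed.

Step 4
Reactants: 3 8-iodo-tetra-O-benzylkaempferol; 5 MOM-protected acetophenone
Product: 6 3,5,7-tris(benzyloxy)-2-[4-(benzyloxy)phenyl]-8-{2-[2,4-bis(benzyloxy)-6-(methoxymethoxy)phenyl]-2-oxoethyl}-4H-chromen-4-one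
Conditions: Pd2(dba)3 (2.5 mol %), XPhos (6 mol %), K3PO4, toluene, 100 °C
Reagents that add atoms: none
Why: Palladium-catalysed ketone α-arylation (oxidative addition of zerovalent palladium into the C–I bond, enolate binding, reductive elimination) with a bulky biarylphosphine should tolerate the doubly ortho-substituted iodide and stop at mono-arylation for steric reasons; no stereocentre is formed.

Step 5
Reactants: 6 MOM-protected deoxybenzoin
Product: 7 3,5,7-tris(benzyloxy)-2-[4-(benzyloxy)phenyl]-8-{2-[2,4-bis(benzyloxy)-6-hydroxyphenyl]-2-oxoethyl}-4H-chromen-4-one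
Conditions: HCl (cat.), MeOH–THF, 40 °C
Reagents that add atoms: none
Why: Acid-catalysed acetal cleavage removes the MOM group, which is especially labile ortho to the ketone, while benzyl ethers and the chromenone are stable to dilute acid; no stereocentre is formed.

Step 6
Reactants: 7 hydroxy deoxybenzoin; 8 4-(benzyloxy)benzoyl chloride
Product: 10 1-[2,4-bis(benzyloxy)-6-hydroxyphenyl]-3-[4-(benzyloxy)phenyl]-2-{3,5,7-tris(benzyloxy)-2-[4-(benzyloxy)phenyl]-4-oxo-4H-chromen-8-yl}propane-1,3-dione, via aryl 4-(benzyloxy)benzoate ester 9 (not isolated)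
Conditions: K2CO3, acetone, 50 °C; work-up at pH 6–7
Reagents that add atoms: none
Why: O-Aroylation of the phenoxide is followed by Baker–Venkataraman rearrangement, in which the benzylic ketone enolate attacks the neighbouring ester through a six-membered transition state and the acyl group moves to carbon; the new methine carbon is stereogenic but freely enolisable, so it is carried as the racemate.

Step 7
Reactants: 10 2-aryl-1,3-diketone
Product: 12 (2R)-4,6-bis(benzyloxy)-2-[4-(benzyloxy)benzoyl]-2-{3,5,7-tris(benzyloxy)-2-[4-(benzyloxy)phenyl]-4-oxo-4H-chromen-8-yl}-1-benzofuran-3(2H)-one, via tertiary α-iodo-1,3-diketone 11 (not isolated)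
Conditions: C2-symmetric N-spiro bis(1,1'-binaphthyl-2,2'-dimethylene)ammonium iodide carrying 3,5-bis(trifluoromethyl)phenyl groups at C-3 and C-3' of one binaphthyl unit (10 mol %), cumene hydroperoxide (2 equiv), toluene, 0 °C to rt
Reagents that add atoms: none
Why: Proposed new method: the hydroperoxide oxidises the ammonium iodide to the ammonium hypoiodite, which iodinates the diketone enol at its central carbon to give 11, and the ring A phenoxide, ion-paired with the chiral cation, displaces iodide from that carbon to form the O–C bond. The closest known reaction type is the chiral quaternary ammonium hypoiodite-catalysed oxidative cycloetherification of ketophenols, which gives 2-acyl-2,3-dihydrobenzofurans and 2-acylchromans with a fully substituted α-carbon; new here are the 1,3-diketone donor and a phenol that sits on the aroyl group, so that the carbonyl lies inside the ring formed. The benzofuranone ring closes 5-exo-tet (phenol oxygen, two ring A carbons, the carbonyl carbon and the iodine-bearing carbon, with iodide leaving outside the ring). The quaternary stereocentre is set by the catalyst: 11 should racemise by reversible C-iodination through the enol, and the enantiomer that closes faster inside the chiral ion pair is drained (dynamic kinetic resolution). The step needs C–O closure to win over cyclodehydration to a 2,3-diarylchromone, over benzofuran or quinone methide formation and over ring iodination; the acid-free, near-neutral medium, the benzyl ether on the 7-oxygen of the chromenone, the single free phenol and the low stationary hypoiodite concentration should secure this.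

Step 8
Reactants: 12 (2R)-2-aroyl-2-aryl-benzofuranone
Product: 14 (2S,8'R)-3',4,5',6,8'-pentahydroxy-2',8'-bis(4-hydroxyphenyl)-8'H-spiro[1-benzofuran-2,9'-furo[2,3-h]chromene]-3,4'-dione, via ring-opened heptahydroxy ketone 13 (not isolated)
Conditions: H2 (1 atm), Pd/C, THF–EtOAc, rt
Reagents that add atoms: none
Why: Hydrogenolysis of the seven benzyl ethers frees the 7-hydroxyl of the chromenone, which adds to the neighbouring 4-hydroxybenzoyl ketone (5-exo-trig hemiketalisation) to close the dihydrofuran ring, the hemiketal carbon settling under thermodynamic control relative to the quaternary carbon, which cannot epimerise under these neutral conditions.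

**Compound list**

1 | kaempferol, 3,5,7-trihydroxy-2-(4-hydroxyphenyl)-4H-chromen-4-one | O=c1c(O)c(-c2ccc(O)cc2)oc2cc(O)cc(O)c12 | starting material
2 | 3,5,7-tris(benzyloxy)-2-[4-(benzyloxy)phenyl]-4H-chromen-4-one | O=c1c(OCc2ccccc2)c(-c2ccc(OCc3ccccc3)cc2)oc2cc(OCc3ccccc3)cc(OCc3ccccc3)c12 | intermediate
3 | 3,5,7-tris(benzyloxy)-2-[4-(benzyloxy)phenyl]-8-iodo-4H-chromen-4-one | O=c1c(OCc2ccccc2)c(-c2ccc(OCc3ccccc3)cc2)oc2c(I)c(OCc3ccccc3)cc(OCc3ccccc3)c12 | intermediate
4 | 1-[2,4-bis(benzyloxy)-6-hydroxyphenyl]ethan-1-one | CC(=O)c1c(O)cc(OCc2ccccc2)cc1OCc1ccccc1 | starting material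
5 | 1-[2,4-bis(benzyloxy)-6-(methoxymethoxy)phenyl]ethan-1-one | CC(=O)c1c(OCOC)cc(OCc2ccccc2)cc1OCc1ccccc1 | intermediate
6 | 3,5,7-tris(benzyloxy)-2-[4-(benzyloxy)phenyl]-8-{2-[2,4-bis(benzyloxy)-6-(methoxymethoxy)phenyl]-2-oxoethyl}-4H-chromen-4-one | O=C(Cc1c(OCc2ccccc2)cc(OCc2ccccc2)c2c(=O)c(OCc3ccccc3)c(-c3ccc(OCc4ccccc4)cc3)oc12)c1c(OCOC)cc(OCc2ccccc2)cc1OCc1ccccc1 | intermediate
7 | 3,5,7-tris(benzyloxy)-2-[4-(benzyloxy)phenyl]-8-{2-[2,4-bis(benzyloxy)-6-hydroxyphenyl]-2-oxoethyl}-4H-chromen-4-one | O=C(Cc1c(OCc2ccccc2)cc(OCc2ccccc2)c2c(=O)c(OCc3ccccc3)c(-c3ccc(OCc4ccccc4)cc3)oc12)c1c(O)cc(OCc2ccccc2)cc1OCc1ccccc1 | intermediate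
8 | 4-(benzyloxy)benzoyl chloride | O=C(Cl)c1ccc(OCc2ccccc2)cc1 | starting material
9 | 3,5-bis(benzyloxy)-2-({3,5,7-tris(benzyloxy)-2-[4-(benzyloxy)phenyl]-4-oxo-4H-chromen-8-yl}acetyl)phenyl 4-(benzyloxy)benzoate (not isolated) | O=C(Cc1c(OCc2ccccc2)cc(OCc2ccccc2)c2c(=O)c(OCc3ccccc3)c(-c3ccc(OCc4ccccc4)cc3)oc12)c1c(OC(=O)c2ccc(OCc3ccccc3)cc2)cc(OCc2ccccc2)cc1OCc1ccccc1 | intermediate
10 | 1-[2,4-bis(benzyloxy)-6-hydroxyphenyl]-3-[4-(benzyloxy)phenyl]-2-{3,5,7-tris(benzyloxy)-2-[4-(benzyloxy)phenyl]-4-oxo-4H-chromen-8-yl}propane-1,3-dione (racemic, enolisable) | O=C(c1ccc(OCc2ccccc2)cc1)C(C(=O)c1c(O)cc(OCc2ccccc2)cc1OCc1ccccc1)c1c(OCc2ccccc2)cc(OCc2ccccc2)c2c(=O)c(OCc3ccccc3)c(-c3ccc(OCc4ccccc4)cc3)oc12 | intermediate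
11 | 2-iodo derivative of 10 at the central carbon (not isolated, configurationally labile) | O=C(c1ccc(OCc2ccccc2)cc1)C(I)(C(=O)c1c(O)cc(OCc2ccccc2)cc1OCc1ccccc1)c1c(OCc2ccccc2)cc(OCc2ccccc2)c2c(=O)c(OCc3ccccc3)c(-c3ccc(OCc4ccccc4)cc3)oc12 | intermediate
12 | (2R)-4,6-bis(benzyloxy)-2-[4-(benzyloxy)benzoyl]-2-{3,5,7-tris(benzyloxy)-2-[4-(benzyloxy)phenyl]-4-oxo-4H-chromen-8-yl}-1-benzofuran-3(2H)-one | O=C1c2c(OCc3ccccc3)cc(OCc3ccccc3)cc2O[C@@]1(C(=O)c1ccc(OCc2ccccc2)cc1)c1c(OCc2ccccc2)cc(OCc2ccccc2)c2c(=O)c(OCc3ccccc3)c(-c3ccc(OCc4ccccc4)cc3)oc12 | intermediate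
13 | (2R)-4,6-dihydroxy-2-(4-hydroxybenzoyl)-2-[3,5,7-trihydroxy-2-(4-hydroxyphenyl)-4-oxo-4H-chromen-8-yl]-1-benzofuran-3(2H)-one (not isolated) | O=C1c2c(O)cc(O)cc2O[C@@]1(C(=O)c1ccc(O)cc1)c1c(O)cc(O)c2c(=O)c(O)c(-c3ccc(O)cc3)oc12 | intermediate
14 | (2S,8'R)-3',4,5',6,8'-pentahydroxy-2',8'-bis(4-hydroxyphenyl)-8'H-spiro[1-benzofuran-2,9'-furo[2,3-h]chromene]-3,4'-dione | O=C1c2c(O)cc(O)cc2O[C@@]12c1c(cc(O)c3c(=O)c(O)c(-c4ccc(O)cc4)oc13)O[C@]2(O)c1ccc(O)cc1 | target

**Summary**

Total step count: 8. Longest linear sequence: 7 steps (kaempferol through steps 1, 2, 4, 5, 6, 7, 8).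

Steps most likely to fail:

Step 7 (proposed new method). The risk is weak enantiofacial discrimination inside the ion pair, or diversion of the diketone into cyclodehydration before oxidation. Fallback, from 10 back to 12: iodine and K2CO3 in THF at 0 °C (classical α-halogenation of a β-diketone followed by intramolecular O-alkylation of the ortho phenoxide, through 11) should give the racemic benzofuranone F1. Preparative HPLC on an amylose tris(3,5-dimethylphenylcarbamate) stationary phase then separates the (2S)-enantiomer F2 from the (2R)-enantiomer, which is 12.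

Step 4. The risk is slow oxidative addition and reductive elimination at the doubly ortho-substituted, electron-rich iodide, so that protodeiodination or enolate self-condensation takes over. Fallback, from 3 back to 6: palladium-catalysed coupling of 3 with the Reformatsky reagent BrZnCH2CO2Et (Pd2(dba)3, XPhos, THF, 60 °C) to the ethyl arylacetate F3, then MeNHOMe·HCl and i-PrMgCl (THF, −20 °C) to the N-methoxy-N-methylamide F4. In parallel, commercial 3,5-bis(benzyloxy)phenol is protected (NaH, MOMCl) to 1,3-bis(benzyloxy)-5-(methoxymethoxy)benzene F5 and lithiated next to the MOM ether (n-BuLi, THF, 0 °C) to the aryllithium F6. Addition of F6 to F4 at −78 °C and NH4Cl quench gives ketone 6.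

Step 8. The risk is over-reduction during hydrogenolysis (cleavage of the benzylic aryl ether bond at the quaternary carbon, or reduction of an aryl ketone) or incomplete removal of seven benzyl groups. Fallback, from 12 back to 14: non-reductive debenzylation with BCl3 and pentamethylbenzene as cation scavenger in CH2Cl2 at −78 °C; 13 forms and closes to 14 as before, and no new compound is involved.

Further compounds

F1 | step 7 | racemic 4,6-bis(benzyloxy)-2-[4-(benzyloxy)benzoyl]-2-{3,5,7-tris(benzyloxy)-2-[4-(benzyloxy)phenyl]-4-oxo-4H-chromen-8-yl}-1-benzofuran-3(2H)-one | O=C1c2c(OCc3ccccc3)cc(OCc3ccccc3)cc2OC1(C(=O)c1ccc(OCc2ccccc2)cc1)c1c(OCc2ccccc2)cc(OCc2ccccc2)c2c(=O)c(OCc3ccccc3)c(-c3ccc(OCc4ccccc4)cc3)oc12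
F2 | step 7 | (2S)-4,6-bis(benzyloxy)-2-[4-(benzyloxy)benzoyl]-2-{3,5,7-tris(benzyloxy)-2-[4-(benzyloxy)phenyl]-4-oxo-4H-chromen-8-yl}-1-benzofuran-3(2H)-one | O=C1c2c(OCc3ccccc3)cc(OCc3ccccc3)cc2O[C@]1(C(=O)c1ccc(OCc2ccccc2)cc1)c1c(OCc2ccccc2)cc(OCc2ccccc2)c2c(=O)c(OCc3ccccc3)c(-c3ccc(OCc4ccccc4)cc3)oc12
F3 | step 4 | ethyl {3,5,7-tris(benzyloxy)-2-[4-(benzyloxy)phenyl]-4-oxo-4H-chromen-8-yl}acetate | CCOC(=O)Cc1c(OCc2ccccc2)cc(OCc2ccccc2)c2c(=O)c(OCc3ccccc3)c(-c3ccc(OCc4ccccc4)cc3)oc12
F4 | step 4 | N-methoxy-N-methyl-2-{3,5,7-tris(benzyloxy)-2-[4-(benzyloxy)phenyl]-4-oxo-4H-chromen-8-yl}acetamide | CON(C)C(=O)Cc1c(OCc2ccccc2)cc(OCc2ccccc2)c2c(=O)c(OCc3ccccc3)c(-c3ccc(OCc4ccccc4)cc3)oc12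
F5 | step 4 | 1,3-bis(benzyloxy)-5-(methoxymethoxy)benzene | COCOc1cc(OCc2ccccc2)cc(OCc2ccccc2)c1
F6 | step 4 | [2,4-bis(benzyloxy)-6-(methoxymethoxy)phenyl]lithium | [Li]c1c(OCOC)cc(OCc2ccccc2)cc1OCc1ccccc1
F0 | step 8 | none | none
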